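The route rests on cutting the C2–C3 bond of ring C. A dirhodium carbenoid generated at C3 from a ring A diazomethyl ketone inserts into one C–H bond of the O1–CH2–aryl ether methylene. That methylene carbon, the future C2, is activated twice: by the lone pair of O1 and by the electron-rich ring B. This single operation closes ring C, forms C2–C3 and sets the C2 stereocentre. The precursor is a fully silylated 6-(arylmethoxy)-2,4-bis(silyloxy)-3-lavandulylphenyl diazomethyl ketone. It is assembled from 2,4,6-trihydroxyacetophenone, a ring B benzyl alcohol and (R)-lavandulol, so the acetyl group, the oxygen pattern and the side-chain stereocentre are bought, not made.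

Key step: step 10

Design notes:
- The acetyl group is carried from the start, so no Friedel–Crafts chemistry is run on the acid-sensitive side chain.
- The side chain is joined by cross-coupling, because a lavandulyl halide is a β-branched, non-allylic electrophile unsuited to C-alkylation of a phenol.
- The three ring A oxygens are told apart in a fixed order: the para oxygen by acidity, one of two equivalent ortho oxygens by mono-etherification, and the coupling site by the directing effect of the last free hydroxyl.
- O5 is silylated, so no O–CH–O hydrogen lies in a 1,6-relation to the carbenoid.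

Abbreviations: TBS = tert-butyldimethylsilyl; TIPS = triisopropylsilyl; ArCH2O = [2-methoxy-4-(triisopropylsilyloxy)phenyl]methoxy; lavandulyl = (2S)-5-methyl-2-(prop-1-en-2-yl)hex-4-en-1-yl on an arene.

Remark on descriptors: the side-chain centre is R in lavandulol, its iodide and its lithium and zinc derivatives, and S once the CH2 group carries the arene. Only the CIP ranking changes; no bond at that centre is ever touched.

Assumption: Rh2(PTTL)4 (dirhodium tetrakis[N-phthaloyl-tert-leucinate]) is taken to mean the enantiomer that delivers the (2S) configuration. Enantiopure (R)-lavandulol is taken as purchasable.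

Step 1
Reactants: 1 4-hydroxy-2-methoxybenzaldehyde
Product: 2 2-methoxy-4-(triisopropylsilyloxy)benzaldehyde
Conditions: TIPSCl, imidazole, DMF, 0 °C to rt
Reagents that add atoms: triisopropylsilyl chloride, CC(C)[Si](Cl)(C(C)C)C(C)C
Why: Silylation of an acidic phenol with a silyl chloride and imidazole is routine, and the bulky TIPS ether should survive the borohydride step and all later steps up to the final fluoride treatment.

Step 2
Reactants: 2 2-methoxy-4-(triisopropylsilyloxy)benzaldehyde
Product: 3 [2-methoxy-4-(triisopropylsilyloxy)phenyl]methanol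
Conditions: NaBH4, MeOH/THF, 0 °C
Reagents that add atoms: none
Why: Borohydride reduction of an aryl aldehyde to the benzyl alcohol is reliable, and the neutral work-up spares this acid-sensitive electron-rich benzyl alcohol.

Step 3
Reactants: 4 1-(2,4,6-trihydroxyphenyl)ethanone
Product: 5 1-[4-(tert-butyldimethylsilyloxy)-2,6-dihydroxyphenyl]ethanone
Conditions: TBSCl (1.05 equiv), imidazole, DMF, −20 to 0 °C
Reagents that add atoms: tert-butyldimethylsilyl chloride, CC(C)(C)[Si](C)(C)Cl
Why: Regioselective phenol silylation is expected because the 4-hydroxyl, para to the acetyl group, is the most acidic and the only one that is neither chelated to nor crowded by the carbonyl group.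

Step 4
Reactants: 5 1-[4-(tert-butyldimethylsilyloxy)-2,6-dihydroxyphenyl]ethanone; 3 [2-methoxy-4-(triisopropylsilyloxy)phenyl]methanol
Product: 6 1-[4-(tert-butyldimethylsilyloxy)-2-hydroxy-6-(ArCH2O)phenyl]ethanone
Conditions: PPh3, DIAD, THF, 0 °C to rt
Reagents that add atoms: none
Why: In this Mitsunobu etherification the two ortho hydroxyls are equivalent and the one left after the first alkylation is locked in a strong hydrogen bond to the carbonyl, so a single mono-ether should form under neutral conditions without ever making an unstable electron-rich benzyl halide.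

Step 5
Reactants: 6 1-[4-(tert-butyldimethylsilyloxy)-2-hydroxy-6-(ArCH2O)phenyl]ethanone
Product: 7 1-[4-(tert-butyldimethylsilyloxy)-2-hydroxy-3-iodo-6-(ArCH2O)phenyl]ethanone
Conditions: NIS (1.0 equiv), DMF, 0 °C, dark
Reagents that add atoms: N-iodosuccinimide, O=C1CCC(=O)N1I
Why: In this electrophilic aromatic iodination the chelated hydroxyl directs the electrophile to its free ortho carbon (between OH and OTBS), as is usual for 2-hydroxy-4,6-dialkoxyacetophenones, and a free phenol reacts with NIS without acid far faster than the diether ring B.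

Step 6
Reactants: 7 1-[4-(tert-butyldimethylsilyloxy)-2-hydroxy-3-iodo-6-(ArCH2O)phenyl]ethanone
Product: 8 1-[2,4-bis(tert-butyldimethylsilyloxy)-3-iodo-6-(ArCH2O)phenyl]ethanone
Conditions: TBSCl, imidazole, DMAP (cat.), DMF, 40 °C
Reagents that add atoms: tert-butyldimethylsilyl chloride, CC(C)(C)[Si](C)(C)Cl
Why: Silylation of the last phenol, hindered and chelated but made more acidic by the ortho iodine, should proceed with DMAP catalysis and gentle warming, and it removes the only acidic proton before the organozinc coupling.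

Step 7
Reactants: 9 (R)-lavandulol
Product: 10 (R)-lavandulyl iodide
Conditions: PPh3, I2, imidazole, CH2Cl2, 0 °C to rt
Reagents that add atoms: iodine, II
Why: Appel-type iodination replaces the primary hydroxyl by iodide through SN2 displacement at CH2, so the neighbouring stereocentre is not involved and keeps its configuration.

Step 8
Reactants: 10 (R)-lavandulyl iodide; 8 1-[2,4-bis(tert-butyldimethylsilyloxy)-3-iodo-6-(ArCH2O)phenyl]ethanone
Product: 13 1-[2,4-bis(tert-butyldimethylsilyloxy)-6-(ArCH2O)-3-lavandulylphenyl]ethanone, via (R)-lavandulyllithium 11 (not isolated), via (R)-lavandulylzinc chloride 12 (not isolated)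
Conditions: 10, t-BuLi (2.0 equiv), Et2O/pentane, −78 °C; ZnCl2, THF, −78 °C to rt; then 8, Pd(OAc)2 (5 mol %), SPhos (10 mol %), THF, 50 °C
Reagents that add atoms: tert-butyllithium, [Li]C(C)(C)C (lithium of intermediate 11 only); zinc dichloride, Cl[Zn]Cl (ZnCl of intermediate 12 only); no atom of either stays in 13
Why: In this Negishi cross-coupling, lithium–iodine exchange at low temperature avoids radical rearrangement of the homoallylic chain, the alkylzinc tolerates the methyl ketone and the silyl ethers, and the bulky biaryl phosphine should drive reductive elimination at the doubly flanked iodide ahead of β-hydride elimination; the stereocentre lies β to the metal and is untouched.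

Step 9
Reactants: 13 1-[2,4-bis(tert-butyldimethylsilyloxy)-6-(ArCH2O)-3-lavandulylphenyl]ethanone
Product: 15 2-diazo-1-[2,4-bis(tert-butyldimethylsilyloxy)-6-(ArCH2O)-3-lavandulylphenyl]ethanone, via trifluoroacetyl 1,3-diketone 14 (not isolated)
Conditions: LiN(SiMe3)2, THF, −78 °C; CF3CO2CH2CF3, −78 °C; aq. NH4Cl; then MsN3, Et3N, H2O (1 equiv), MeCN, rt
Reagents that add atoms: methanesulfonyl azide, CS(=O)(=O)N=[N+]=[N-] (the two diazo nitrogens); 2,2,2-trifluoroethyl trifluoroacetate, O=C(OCC(F)(F)F)C(F)(F)F (CF3CO of intermediate 14 only, lost again)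
Why: In this detrifluoroacetylative diazo transfer the kinetic lithium enolate of the methyl ketone is C-trifluoroacetylated, and the activated 1,3-diketone then takes the diazo group from the sulfonyl azide while the trifluoroacetyl group leaves as the N-acyl sulfonamide, under conditions mild enough for the silyl ethers and the benzylic ether.

Step 10
Reactants: 15 2-diazo-1-[2,4-bis(tert-butyldimethylsilyloxy)-6-(ArCH2O)-3-lavandulylphenyl]ethanone
Product: 16 (2S)-5,7-bis(tert-butyldimethylsilyloxy)-2-[2-methoxy-4-(triisopropylsilyloxy)phenyl]-6-lavandulylchroman-4-one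
Conditions: Rh2(PTTL)4 (2 mol %, one enantiomer, chosen for 16), toluene, 0 °C, slow addition of 15
Reagents that add atoms: none
Why: The dirhodium catalyst expels N2 from the diazo ketone to give an electrophilic carbenoid at C3, which inserts into one of the two diastereotopic C–H bonds of the O1–CH2 group through a concerted three-centre transition state with hydride-transfer character. The reaction type is the known dirhodium-tetracarboxylate-catalysed intramolecular C–H insertion of 2-alkoxyaryl diazo ketones next to the ether oxygen, which gives chroman-4-ones. Ring C closes as a six-membered ring by 1,6-insertion (carbenoid carbon C3 as atom 1, the methylene carbon C2 as atom 6); a five-membered alternative is excluded because atom 5 is O1 and bears no hydrogen. The C2 stereocentre is set by the catalyst alone, since the pocket formed by the four N-phthaloyl-tert-leucinate ligands presents the carbenoid to one benzylic hydrogen, and the remote side-chain centre should have no influence. The step needs chemoselectivity for insertion over attack of O1 on the carbenoid (oxonium ylide, then 1,2-benzyl shift to a benzofuran-3-one) and over reaction at the side-chain alkenes or at O5. Four features of the substrate secure this: the electron-rich ring B makes the C2–H bonds hydridic, O1 is a weakly basic aryl ether oxygen conjugated to the acyl-bearing ring, the silyl group on O5 has no C–H bond alpha to oxygen, and the alkenes could be reached only through rings of eight or more members; carboxylate ligands in a non-polar solvent add to this.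

Step 11
Reactants: 16 (2S)-5,7-bis(tert-butyldimethylsilyloxy)-2-[2-methoxy-4-(triisopropylsilyloxy)phenyl]-6-lavandulylchroman-4-one
Product: 17 (2S)-5,7-dihydroxy-2-(4-hydroxy-2-methoxyphenyl)-6-lavandulylchroman-4-one (target)
Conditions: Bu4NF, AcOH (1:1.1), THF, 0 °C to rt
Reagents that add atoms: none
Why: Fluoride-mediated desilylation cleaves all three aryl silyl ethers at once, and the acetic acid buffer keeps phenoxides from opening ring C by retro-oxa-Michael reaction (which would scramble C2) while staying too weakly acidic to cyclise the side-chain alkenes onto the neighbouring phenols.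

Compound list
1 | 4-hydroxy-2-methoxybenzaldehyde | COc1cc(O)ccc1C=O | starting material
2 | 2-methoxy-4-(triisopropylsilyloxy)benzaldehyde | COc1cc(O[Si](C(C)C)(C(C)C)C(C)C)ccc1C=O | intermediate
3 | [2-methoxy-4-(triisopropylsilyloxy)phenyl]methanol | COc1cc(O[Si](C(C)C)(C(C)C)C(C)C)ccc1CO | intermediate
4 | 1-(2,4,6-trihydroxyphenyl)ethanone (2,4,6-trihydroxyacetophenone) | CC(=O)c1c(O)cc(O)cc1O | starting material
5 | 1-[4-(tert-butyldimethylsilyloxy)-2,6-dihydroxyphenyl]ethanone | CC(=O)c1c(O)cc(O[Si](C)(C)C(C)(C)C)cc1O | intermediate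
6 | 1-[4-(tert-butyldimethylsilyloxy)-2-hydroxy-6-{[2-methoxy-4-(triisopropylsilyloxy)phenyl]methoxy}phenyl]ethanone | CC(=O)c1c(O)cc(O[Si](C)(C)C(C)(C)C)cc1OCc2ccc(O[Si](C(C)C)(C(C)C)C(C)C)cc2OC | intermediate
7 | 1-[4-(tert-butyldimethylsilyloxy)-2-hydroxy-3-iodo-6-{[2-methoxy-4-(triisopropylsilyloxy)phenyl]methoxy}phenyl]ethanone | CC(=O)c1c(O)c(I)c(O[Si](C)(C)C(C)(C)C)cc1OCc2ccc(O[Si](C(C)C)(C(C)C)C(C)C)cc2OC | intermediate
8 | 1-[2,4-bis(tert-butyldimethylsilyloxy)-3-iodo-6-{[2-methoxy-4-(triisopropylsilyloxy)phenyl]methoxy}phenyl]ethanone | CC(=O)c1c(O[Si](C)(C)C(C)(C)C)c(I)c(O[Si](C)(C)C(C)(C)C)cc1OCc2ccc(O[Si](C(C)C)(C(C)C)C(C)C)cc2OC | intermediate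
9 | (R)-lavandulol, (2R)-5-methyl-2-(prop-1-en-2-yl)hex-4-en-1-ol | C=C(C)[C@@H](CC=C(C)C)CO | starting material
10 | (R)-lavandulyl iodide, (3R)-3-(iodomethyl)-2,6-dimethylhepta-1,5-diene | C=C(C)[C@@H](CC=C(C)C)CI | intermediate
11 | (R)-lavandulyllithium | C=C(C)[C@@H](CC=C(C)C)C[Li] | intermediate (not isolated)
12 | (R)-lavandulylzinc chloride | C=C(C)[C@@H](CC=C(C)C)C[Zn]Cl | intermediate (not isolated)
13 | 1-[2,4-bis(tert-butyldimethylsilyloxy)-6-{[2-methoxy-4-(triisopropylsilyloxy)phenyl]methoxy}-3-[(2S)-5-methyl-2-(prop-1-en-2-yl)hex-4-en-1-yl]phenyl]ethanone | C=C(C)[C@@H](CC=C(C)C)Cc1c(O[Si](C)(C)C(C)(C)C)cc(OCc2ccc(O[Si](C(C)C)(C(C)C)C(C)C)cc2OC)c(C(C)=O)c1O[Si](C)(C)C(C)(C)C | intermediate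
14 | 4,4,4-trifluoro-1-[2,4-bis(tert-butyldimethylsilyloxy)-6-{[2-methoxy-4-(triisopropylsilyloxy)phenyl]methoxy}-3-[(2S)-5-methyl-2-(prop-1-en-2-yl)hex-4-en-1-yl]phenyl]butane-1,3-dione | C=C(C)[C@@H](CC=C(C)C)Cc1c(O[Si](C)(C)C(C)(C)C)cc(OCc2ccc(O[Si](C(C)C)(C(C)C)C(C)C)cc2OC)c(C(=O)CC(=O)C(F)(F)F)c1O[Si](C)(C)C(C)(C)C | intermediate (not isolated)
15 | 2-diazo-1-[2,4-bis(tert-butyldimethylsilyloxy)-6-{[2-methoxy-4-(triisopropylsilyloxy)phenyl]methoxy}-3-[(2S)-5-methyl-2-(prop-1-en-2-yl)hex-4-en-1-yl]phenyl]ethanone | C=C(C)[C@@H](CC=C(C)C)Cc1c(O[Si](C)(C)C(C)(C)C)cc(OCc2ccc(O[Si](C(C)C)(C(C)C)C(C)C)cc2OC)c(C(=O)C=[N+]=[N-])c1O[Si](C)(C)C(C)(C)C | intermediate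
16 | (2S)-5,7-bis(tert-butyldimethylsilyloxy)-2-[2-methoxy-4-(triisopropylsilyloxy)phenyl]-6-[(2S)-5-methyl-2-(prop-1-en-2-yl)hex-4-en-1-yl]chroman-4-one | C=C(C)[C@@H](CC=C(C)C)Cc1c(O[Si](C)(C)C(C)(C)C)cc2c(c1O[Si](C)(C)C(C)(C)C)C(=O)C[C@@H](c1ccc(O[Si](C(C)C)(C(C)C)C(C)C)cc1OC)O2 | intermediate
17 | (2S)-5,7-dihydroxy-2-(4-hydroxy-2-methoxyphenyl)-6-[(2S)-5-methyl-2-(prop-1-en-2-yl)hex-4-en-1-yl]chroman-4-one | C=C(C)[C@@H](CC=C(C)C)Cc1c(O)cc2c(c1O)C(=O)C[C@@H](c1ccc(O)cc1OC)O2 | target

Total steps: 11. Longest linear sequence: 9 steps (steps 1, 2, 4, 5, 6, 8, 9, 10, 11, counted from 4-hydroxy-2-methoxybenzaldehyde).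

Steps most likely to fail

1. Step 10. The carbenoid may be captured by the lone pair of O1 to give an oxonium ylide whose benzyl group then migrates, or the chiral catalyst may discriminate poorly between the two diastereotopic hydrogens. The fallback closes ring C through the O1–C2 bond by oxa-Michael addition instead.
   - It sets out from ketone 13. Oxidative removal of the electron-rich benzyl group with DDQ in buffered wet CH2Cl2 at 0 °C should give 1-[6-hydroxy-2,4-bis(tert-butyldimethylsilyloxy)-3-lavandulylphenyl]ethanone F1 and return aldehyde 2.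
   - Double deprotonation of F1 with LiN(SiMe3)2 in THF at −78 °C and addition of aldehyde 2 should give the β-hydroxy ketone aldol adduct F2. Its benzylic hydroxyl, activated by ring B, is eliminated with pyridinium p-toluenesulfonate in warm toluene to the (E)-2'-hydroxychalcone F3.
   - A mild amine base (i-Pr2NEt, toluene, 40 °C) should close ring C to flavanone 16 together with its C2 epimer, the (2R)-configured silylated flavanone F4. The two are diastereomers and are separated by preparative HPLC; F4 is returned to the equilibrium through F3 under the same base.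
   - The fallback rejoins the route at 16.

2. Step 8. Oxidative addition and transmetalation at an iodide flanked by two silyl ethers may be slow, so that β-hydride elimination of the alkylpalladium intermediate or simple reduction of the iodide takes over. The fallback makes the bond one step earlier, at a less hindered carbon, with a boron nucleophile.
   - It sets out from iodophenol 7 and iodide 10. (R)-Lavandulyllithium 11, made as before, is trapped with B-methoxy-9-borabicyclo[3.3.1]nonane to give the lithium B-lavandulyl-B-methoxy-9-borabicyclononane borinate F5.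
   - B-alkyl Suzuki–Miyaura coupling of F5 with 7 (Pd(dppf)Cl2, K3PO4, DMF/THF, rt to 50 °C) tolerates the free hydroxyl and should give 1-[4-(tert-butyldimethylsilyloxy)-2-hydroxy-6-(ArCH2O)-3-lavandulylphenyl]ethanone F6.
   - Silylation of F6 (TBSCl, imidazole, DMAP, DMF) rejoins the route at 13.

3. Step 5. Iodination may go to the carbon para to the hydroxyl or onto ring B, giving inseparable or useless regioisomers. The fallback fixes the position by symmetry before ring B is present.
   - It sets out from diol 5. NIS (1 equiv, DMF, 0 °C) can give only one mono-iodide, 1-[4-(tert-butyldimethylsilyloxy)-2,6-dihydroxy-3-iodophenyl]ethanone F7.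
   - Mitsunobu etherification of F7 with alcohol 3 (PPh3, DIAD, THF) is expected at the hydroxyl that is not flanked by iodine, which rejoins the route at 7.

Further compounds
F1 | step 10 | 1-[6-hydroxy-2,4-bis(tert-butyldimethylsilyloxy)-3-[(2S)-5-methyl-2-(prop-1-en-2-yl)hex-4-en-1-yl]phenyl]ethanone | C=C(C)[C@@H](CC=C(C)C)Cc1c(O[Si](C)(C)C(C)(C)C)cc(O)c(C(C)=O)c1O[Si](C)(C)C(C)(C)C
F2 | step 10 | 3-hydroxy-1-[6-hydroxy-2,4-bis(tert-butyldimethylsilyloxy)-3-[(2S)-5-methyl-2-(prop-1-en-2-yl)hex-4-en-1-yl]phenyl]-3-[2-methoxy-4-(triisopropylsilyloxy)phenyl]propan-1-one (both carbinol epimers) | C=C(C)[C@@H](CC=C(C)C)Cc1c(O[Si](C)(C)C(C)(C)C)cc(O)c(C(=O)CC(O)c2ccc(O[Si](C(C)C)(C(C)C)C(C)C)cc2OC)c1O[Si](C)(C)C(C)(C)C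
F3 | step 10 | (E)-1-[6-hydroxy-2,4-bis(tert-butyldimethylsilyloxy)-3-[(2S)-5-methyl-2-(prop-1-en-2-yl)hex-4-en-1-yl]phenyl]-3-[2-methoxy-4-(triisopropylsilyloxy)phenyl]prop-2-en-1-one | C=C(C)[C@@H](CC=C(C)C)Cc1c(O[Si](C)(C)C(C)(C)C)cc(O)c(C(=O)/C=C/c2ccc(O[Si](C(C)C)(C(C)C)C(C)C)cc2OC)c1O[Si](C)(C)C(C)(C)C
F4 | step 10 | (2R)-5,7-bis(tert-butyldimethylsilyloxy)-2-[2-methoxy-4-(triisopropylsilyloxy)phenyl]-6-[(2S)-5-methyl-2-(prop-1-en-2-yl)hex-4-en-1-yl]chroman-4-one | C=C(C)[C@@H](CC=C(C)C)Cc1c(O[Si](C)(C)C(C)(C)C)cc2c(c1O[Si](C)(C)C(C)(C)C)C(=O)C[C@H](c1ccc(O[Si](C(C)C)(C(C)C)C(C)C)cc1OC)O2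
F5 | step 8 | lithium 9-methoxy-9-[(2R)-5-methyl-2-(prop-1-en-2-yl)hex-4-en-1-yl]-9-boranuidabicyclo[3.3.1]nonane | C=C(C)[C@@H](CC=C(C)C)C[B-]1(OC)C2CCCC1CCC2.[Li+]
F6 | step 8 | 1-[4-(tert-butyldimethylsilyloxy)-2-hydroxy-6-{[2-methoxy-4-(triisopropylsilyloxy)phenyl]methoxy}-3-[(2S)-5-methyl-2-(prop-1-en-2-yl)hex-4-en-1-yl]phenyl]ethanone | C=C(C)[C@@H](CC=C(C)C)Cc1c(O[Si](C)(C)C(C)(C)C)cc(OCc2ccc(O[Si](C(C)C)(C(C)C)C(C)C)cc2OC)c(C(C)=O)c1O
F7 | step 5 | 1-[4-(tert-butyldimethylsilyloxy)-2,6-dihydroxy-3-iodophenyl]ethanone | CC(=O)c1c(O)cc(O[Si](C)(C)C(C)(C)C)c(I)c1O
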